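Look first at time: the teal run stands at 0.048 M of product after 13 h and at 0.055 M after 30 h, well short of its substrate charge. So ask first what the end state is, and only then how fast it comes.

| setting | teal | red | grey | green | violet |
|---|---|---|---|---|---|
| substrate | 0.200 M | 0.0800 M | 0.300 M | 0.200 M | 0.200 M |
| partner | 0.240 M | 0.120 M | 0.240 M | 0.240 M | 0.240 M |
| catalyst | 0.00600 M | 0.00600 M | 0.00600 M | 0.0120 M | 0.0210 M |
| time |  |  |  |  | 30 h |

| run | time / h | [product] / M |
|---|---|---|
| teal run | 2.3 | 0.028 |
| teal run | 6.9 | 0.041 |
| teal run | 13 | 0.048 |
| teal run | 21 | 0.049 |
| teal run | 30 | 0.055 |
| red run | 2.3 | 0.004 |
| red run | 6.9 | 0.018 |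
| red run | 13 | 0.019 |
| red run | 21 | 0.022 |
| red run | 30 | 0.022 |
| grey run | 2.3 | 0.031 |
| grey run | 6.9 | 0.055 |
| grey run | 13 | 0.057 |
| grey run | 21 | 0.059 |
| grey run | 30 | 0.066 |
| green run | 2.3 | 0.046 |
| green run | 6.9 | 0.067 |
| green run | 13 | 0.077 |
| green run | 21 | 0.083 |
| green run | 30 | 0.081 |

(scatter of a reading: 0.003 M)

1. apparent order in [partner] of the starting rate, round the charge of the teal run (the rate where two percent of its substrate have turned into product)
2. apparent order in [substrate] of the starting rate, round the charge of the teal run (the rate where two percent of its substrate have turned into product) (one fixed amount of product, the same in the runs compared)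
3. product in the violet run at 30 h, as a share of the substrate charged

- Overall: substrate + partner -> product, with catalyst as catalyst.
- Constant volume, constant temperature.
- A reading of a species includes what of it is bound.
- "The second partner" is partner.
- An order is taken over about fifteen percent of the charge, up and down.

Bracket the violet run. From above stands its whole substrate charge, since substrate is the limiting reagent, with 0.200 M charged, less than the 0.240 M of partner. Now tighten that. Going from teal to green takes the catalyst to twice its charge but raises the product read at 30 h by a factor of 1.47, less than that. If the gain stays less than proportional, then scaling green by catalyst caps violet at 70.9% of its charge. From below, take it that more catalyst gives no less product, so violet reaches at least green's 40.5%.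

To go further, compare shares of the charge read at 30 h: the grey run has turned 22.0% into product, less than the 27.5% of the teal run. A larger charge converting a smaller share suggests a loss of substrate that needs no catalyst and is second order in substrate. Suppose so, and let the product route be first order in substrate and in catalyst. Then substrate goes to product with the share m/(m + c(substrate)), and summing that share as c(substrate) falls from the charge to nothing gives an end product of m·ln(1 + charge/m). Choose m from the teal run, so that this end product meets its last reading: a ratio of charge to m of 8 puts m at 0.0250 M, the crossing concentration: the c(substrate) at which the two routes consume substrate equally. That m gives an end product of 0.0549 M in the teal run, against the 0.055 M read at 30 h. Under the same supposition m grows in step with catalyst, so the violet run has m = 0.0875 M, and my reckoning gives 0.104 M, or 52.0% of its charge.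

The forecast says 56% (46% to 67%), inside the bracket, with order 0.5 in partner (0.1 to 1) and 0.5 in substrate (0.2 to 0.9), on the view that “the catalyst is probably dying”.

The flask gives 51.5% in the violet run, with orders of 1.1 in partner and 0.87 in substrate.

    catalyst + substrate ⇌ catalyst-substrate complex, settled at all times (0.5180 /M)
    catalyst-substrate complex + partner ⇌ ternary complex, settled at all times (2.820 /M)
    ternary complex → product + catalyst (56.52 /h)
    2 substrate → homo dimer (1.894 /M/h)

The main reason for the violet shortfall is the turning of substrate into homo dimer: without that step the violet run reaches 97.5% instead of 51.5%. In the violet run the charge stands at 2.29 times m, so by this reckoning the route to homo dimer starts ahead of the route to product. On the grey run, teal's m with a charge of 0.300 M gives 0.0641 M, and its reading at 30 h is 0.066 M.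

Readings and results were computed from invented constants, and the scatter is random.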